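## The problem

Compound 38 is a labdane of the antipodal (ent) series. It is a trans-fused decalin (ring A = C1–C5 and C10, ring B = C5–C10) whose C9 carries the chain C11–C15 ending in a free acid, and whose C18 oxygen is esterified with angelic acid. Six stereocentres must be set: the contiguous triad C4 (quaternary), C5 and C10 (quaternary), the tertiary carbinol C8, C9, and the remote C13. The axial CH3-20 on C10 governs ring B, so C8 and C9 can be derived from C10 by steric approach control, and C5 and C10 control each other through conjugate addition and enolate trapping. C13 lies five bonds from the nearest ring stereocentre and has to come from the chiral pool. C4 is the centre that simple substrate control cannot reach: CH3-19 and the CH2O carbon C18 are nearly the same size, so an alkylation at C4 would not tell them apart unless one of them is tied down. The angelate isomerises to the tiglate under base and would not survive hydride, borane or hydrogenation. The tertiary C8 hydroxyl dehydrates in acid, and the C15 acid must be freed last without touching either. The feature that opens the route is that C18 and C1 are 1,4-related across ring A (C4–C5–C10–C1) while C1, C2 and C3 are bare methylenes in 38. C18 can therefore be held as the carbonyl of a δ-lactone whose ring oxygen sits on C1, a vinyl group on C1 supplies C2 and C3, and a [3,3] shift that makes C3–C4 leaves only a C1=C2 double bond to be hydrogenated away.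

## Retrosynthesis

**C15 acid and C18 ester (38 ⇒ 37 ⇒ 34 + 35).** No skeletal bond is cut. The acid is traced to methyl ester 37 and the C18–O acyl bond to diol 34 and angelic acid 35. Acylating last keeps the Z-alkene away from every base, hydride and hydrogenation of the route. Diol 34 has no sensitive group. The forward steps must acylate the neopentyl primary hydroxyl beside the tertiary one without Z-to-E isomerisation, and then cleave a methyl ester beside the angelate.

**C8–O (34 ⇒ 33 ⇒ 31).** The tertiary alcohol is traced to the exocyclic alkene 31; benzyl ether 33 is the hydration product. The neighbouring cut, methyl addition to ketone 30, would bring the nucleophile in from the equatorial side and give the C8 epimer. Hydration puts oxygen equatorial and CH3-17 axial, as required. The precursor has one stereocentre fewer. The forward step must be Markovnikov and must attack C8 from the face away from CH3-20.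

**C8=C17 and the C8 oxygen (31 ⇒ 30 ⇒ 29 ⇒ 27).** The methylene is cut by a Wittig disconnection to ketone 30, the ketone comes from alcohol 29, and 29 from the trisubstituted alkene 27 by hydroboration, which also places H-9. This is preferred to hydroxylating a C8 enolate and methylenating a C9 ketone flanked by two fully substituted carbons. C9 is self-correcting here, because it sits next to the ketone in 30 and relaxes to the equatorial chain. The precursor 27 has no stereocentre in ring B except C5 and C10.

**C9–C11 (27 ⇒ 21 + 25).** The chain is cut at the sp2–sp3 bond, giving enol triflate 21 and iodo ester 25, which is used as alkylzinc 26. A cut at C11–C12 would need an sp3–sp3 coupling of two β-branched partners, and a cut at C12–C13 would destroy the C13 stereocentre. Iodide 25 carries C13 intact and comes in two steps from lactone 24 and the half-ester 22. The forward coupling must tolerate the ester and a triflate next to quaternary C10.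

**Adjustments on the bicycle (21 ⇒ 20 ⇒ 19 ⇒ 18 ⇒ 17 ⇒ 16).** No skeletal bond is cut. The triflate comes from ketone 20 (only C8 can enolise), the ketone from dioxolane 19, the benzyl ether from alcohol 18, the alcohol from acid 17, and 17 from the octalin acid 16. Benzyl is chosen because it is removed by hydrogenolysis at a stage where no alkene is left and the angelate is not yet on.

**C3–C4 (16 ⇒ 13), the key cut.** Ring A is opened at C3–C4 and C18 is re-attached through oxygen to C1, which gives the vinyl δ-lactone 13 on ring B. Against an alkylation at C4, this cut makes the C3–C4 bond inside a bicyclic array (ketene acetal 14), so the face of C4 is fixed by geometry and not by the size of CH3 against CH2O. The precursor has one ring and one quaternary centre fewer, and its C4 configuration is irrelevant. The forward step is the thermal rearrangement of 14 to silyl ester 15.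

**Lactone C–O and ketal (13 ⇒ 12 ⇒ 10).** The dioxolane is removed to keto lactone 12, and the lactone is traced to the 1,5-diol 10 by oxidative lactonisation through lactol 11. This avoids carrying a free acid through Lewis-acid chemistry and closes the lactone with retention at C1. The ketal is needed so that only C4–H is acidic in the key step.

**C10–C1 (10 ⇒ 7 + 8).** The aldol cut gives the silyl enol ether 7 and acrolein 8, with the primary silyl ether 9 as the first adduct. Acrolein brings C1, C2 and C3 in one step. A vinyl-metal addition to a C10 aldehyde would cost two more steps. The forward step must add anti to the C5 substituent (C10) and place the C1 oxygen correctly.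

**C4–C5 and the C18 oxygen (7 ⇒ 6 ⇒ 4 ⇒ 1 + 2).** The bis-silyl compound 7 comes from alcohol 6, and 6 from the isopropenyl enol ether 4 by hydroboration through borane 5. The hydroboration is done before the vinyl group exists, since a borane could not tell the two alkenes apart later. Enol ether 4 is cut at C4–C5 to enone 1 and Grignard reagent 2; the magnesium enolate 3 is stored as its silyl ether so that the C9–C10 enolate regiochemistry is kept. The forward addition must set C5 by catalyst control.

## Roads not taken

**Alternative 1:** The cut is C8–C9 of ring B together with the C12–O bond of an 8,12-lactone. In the forward step SmI2 would reduce a C8 methyl ketone to a ketyl that adds to C9 of an enoate on C10, and the samarium alkoxide would then close the lactone to give A1.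
- Merits: ring B, the C8 carbinol with its methyl group and C9 arise in one step. This is better than the chosen plan, which spends six steps (12 and 15–19) on C8 and C9.
- Weak points: the step does nothing for C4, which would have to be set earlier on a monocyclic ring A where nothing separates CH3 from CH2O. After A1 the chain must be grown from the C12 carbonyl, and C13 must be created on an open chain far from any ring stereocentre, which calls for an auxiliary and a one-carbon homologation.
- Comparison: the chosen plan sets against the one-step C8/C9 advantage a C4 centre fixed by a tether and a C13 centre that is bought and coupled intact.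

**Alternative 2:** The cut is C3–C4 and C5–C10 at once. The forward step is an intramolecular Diels–Alder reaction between a C3=C2–C1=C10 diene unit and a C4=C5 α-methyl enoate unit joined through C6–C9, giving A2.
- Merits: both rings and C4, C5 and C10 form in one step with the chain already in place. If it worked, this would be the shorter and more convergent route, and it forms the same C3–C4 bond and the same C1=C2 alkene as the chosen plan.
- Weak points: the diene terminus C10 is fully substituted and carries an inward methyl group, the dienophile is trisubstituted, and two quaternary centres must form in one cycloaddition. The C4 configuration depends on the endo or exo placement of the ester, which is again the small difference between CH3 and a carboxyl carbon. The C8 silyl ether still needs oxidation, methylenation and hydration.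
- Comparison: the chosen plan sets against the convergence a unimolecular step in which the face at C4 is dictated by the tether, and it forms one quaternary centre at a time.

**Alternative 3:** The cut is C9–C10, with C4 set beforehand by asymmetric catalysis on ring A. In the forward step TiCl4 would activate a C6 ketone conjugated to C5=C10, an allylsilane terminus C9 would add to C10, and silicon would leave to give the C8=C17 methylene of A3.
- Merits: the exocyclic alkene and the whole chain with C13 arrive together. This is better than the chosen plan, which needs four steps from 21 to reach alkene 31. C4 would also not depend on the substrate.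
- Weak points: C10, C9 and C5 must then be set relative to C4, whose two substituents are nearly equal, so the relay from C4 to C10 is weak. The addition must create a quaternary centre at the β-carbon of a tetrasubstituted enone, and the C6 ketone must later be removed.
- Comparison: the chosen plan runs the relay the other way, from C5 and C10 to C4 through a rigid bicyclic transition state.

Key step: step 7

Assumption (step 1): the sense of induction is set by the antipode of the ferrocenyl diphosphine; the antipode that gives (3R)-4 is used, both being commercial.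

Assumption (step 13): methyl hydrogen (3R)-3-methylglutarate 22 is taken as a commercial, enantiopure half-ester; from its antipode, borane reduction of the acid terminus would lead to the same lactone 24.

## Route

Labdane numbering is used for all bicyclic compounds and their precursors.

Step 1
Reactants: 1 2-methylcyclohex-2-en-1-one; 2 isopropenylmagnesium bromide
Product: 4 triethyl{[(3R)-2-methyl-3-(prop-1-en-2-yl)cyclohex-1-en-1-yl]oxy}silane, via magnesium enolate 3 (not isolated)
Conditions: CuBr·SMe2 (5 mol %), Josiphos ligand (R)-1-[(SP)-2-(diphenylphosphino)ferrocenyl]ethyldicyclohexylphosphine (6 mol %), tBuOMe, −78 °C; then Et3SiCl, Et3N, DMPU, −78 °C → rt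
Reagents that add atoms: chlorotriethylsilane, CC[Si](Cl)(CC)CC
Why: Copper-catalysed asymmetric conjugate addition of a Grignard reagent to a cyclic enone; the chiral diphosphine sets C5, and O-silylation of enolate 3 stores the C9=C10 enolate regiochemistry.

Step 2
Reactants: 4 triethyl{[(3R)-2-methyl-3-(prop-1-en-2-yl)cyclohex-1-en-1-yl]oxy}silane
Product: 6 2-[(1R)-2-methyl-3-(triethylsilyloxy)cyclohex-2-en-1-yl]propan-1-ol (both C4 epimers), via B-alkyl-9-borabicyclononane 5 (not isolated)
Conditions: 9-BBN, THF, 0 °C → rt; then 30% H2O2, 3 M NaOH, 0 °C
Reagents that add atoms: hydrogen peroxide, OO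
Why: Anti-Markovnikov hydroboration–oxidation of the 1,1-disubstituted alkene; the tetrasubstituted silyl enol ether should be inert to 9-BBN. The new C4 centre is uncontrolled and is planarised in step 7.

Step 3
Reactants: 6 2-[(1R)-2-methyl-3-(triethylsilyloxy)cyclohex-2-en-1-yl]propan-1-ol
Product: 7 triethylsilyl ether of 6 (bis-silyl compound; both C4 epimers)
Conditions: Et3SiCl, imidazole, CH2Cl2, 0 °C
Reagents that add atoms: chlorotriethylsilane, CC[Si](Cl)(CC)CC
Why: Standard silylation of a primary alcohol; it keeps the hydroxyl from quenching the Lewis acid of step 4.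

Step 4
Reactants: 7 bis-silyl compound; 8 acrolein
Product: 10 (2S,3R)-2-[(1R)-1-hydroxyprop-2-en-1-yl]-3-(1-hydroxypropan-2-yl)-2-methylcyclohexan-1-one (both C4 epimers), via primary silyl ether 9 (not isolated)
Conditions: BF3·OEt2, CH2Cl2, −78 °C; then 1 M HCl, THF, 0 °C
Reagents that add atoms: none
Why: Mukaiyama aldol addition (1,2-addition to the activated enal); acrolein should enter anti to the C5 substituent, which sets C10 with CH3-20 trans to H-5. In the open transition state the vinyl group should lie beside CH3-20 and not beside the branched C5, which puts the C1 oxygen syn to C5; dilute acid then removes the primary silyl ether.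

Step 5
Reactants: 10 diol ketone
Product: 12 vinyl δ-lactone with C9 ketone (C18 carbonyl, ring oxygen on C1; H-5 trans to CH3-20, vinyl on C1 cis to CH3-20; both C4 epimers), via lactol 11 (not isolated)
Conditions: TEMPO (20 mol %), PhI(OAc)2 (2.5 equiv), CH2Cl2, rt
Reagents that add atoms: none
Why: Oxidative lactonisation of a 1,5-diol; the primary alcohol is oxidised first, the aldehyde closes to lactol 11 with the C1 hydroxyl, and 11 is oxidised to the lactone with retention at C1.

Step 6
Reactants: 12 keto lactone
Product: 13 vinyl δ-lactone with C9 dioxolane (both C4 epimers)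
Conditions: Me3SiOCH2CH2OSiMe3, Me3SiOTf (5 mol %), CH2Cl2, −78 → −20 °C
Reagents that add atoms: 1,2-bis(trimethylsilyloxy)ethane, C[Si](C)(C)OCCO[Si](C)(C)C
Why: Noyori ketalisation under aprotic conditions, which spares the allylic lactone; with the ketone masked, C4–H is the only acidic hydrogen in step 7 and no ketone enolate can attack the lactone.

Step 7
Reactants: 13 vinyl δ-lactone with C9 dioxolane
Product: 16 octalin acid (C1=C2; C4 bears CH3-19 and the C18 carboxyl trans to CH3-20; trans ring fusion; C9 dioxolane), via silyl ketene acetal 14 (not isolated), via silyl ester 15 (not isolated)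
Conditions: LiN(iPr)2, tBuMe2SiCl, THF–DMPU, −78 °C → rt; then toluene, 110–150 °C (sealed tube); then 10% aq. citric acid, THF, rt
Reagents that add atoms: none
Why: Deprotonation of 13 at C4 and O-silylation give ketene acetal 14, whose enol geometry is fixed by the ring. On heating, the six atoms C4=C18–O–C1–C2=C3 undergo a concerted [3,3] sigmatropic shift through a boat, because the C5–C10 tether joins C4 and C1; the C3–C4 bond forms, the C1–O bond breaks, and silyl ester 15 is hydrolysed to 16. The closest known reaction type is the Ireland–Claisen rearrangement of lactone silyl ketene acetals, in which vinyl lactones give cycloalkene carboxylic acids. Ring A closes in a sigmatropic, suprafacial mode by joining the vinyl terminus C3 to C4 across the lactone, with the new C1=C2 double bond inside the ring that forms. The new stereocentre C4 is controlled by the C1 stereocentre and the tether: the vinyl group stands cis to CH3-20, C3 can reach only that face of C4, and C18 is left trans to CH3-20 whichever C4 epimer of 13 is used. The step needs periselectivity for the [3,3] path over O-to-C silyl migration and over β-elimination of the allylic carboxylate, which low-temperature silylation and a non-polar thermolysis medium serve. It also needs the boat to accept the trans-fused ring B, which the long partial bonds of an early transition state should allow at 110–150 °C.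

Step 8
Reactants: 16 octalin acid
Product: 17 decalin acid (C1–C2 saturated; otherwise as 16)
Conditions: H2 (1 atm), Pd/C, EtOAc, rt
Reagents that add atoms: none
Why: Heterogeneous hydrogenation of a cis-disubstituted ring alkene; no stereocentre is formed and the dioxolane is inert.

Step 9
Reactants: 17 decalin acid
Product: 18 C18 primary alcohol (C9 dioxolane)
Conditions: LiAlH4, THF, 0 °C → reflux
Reagents that add atoms: none
Why: Hydride reduction of a neopentyl carboxylic acid to the primary alcohol; the ketal is stable.

Step 10
Reactants: 18 C18 alcohol
Product: 19 C18 benzyl ether (C9 dioxolane)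
Conditions: NaH, PhCH2Br, Bu4NI (cat.), THF–DMF, 0 °C → rt
Reagents that add atoms: benzyl bromide, BrCc1ccccc1
Why: Williamson etherification; the benzyl group survives acid, base, organometallics, borane and divalent mercury and is removed by hydrogenolysis in step 20.

Step 11
Reactants: 19 benzyl ether ketal
Product: 20 C9 ketone (18-benzyloxy; C4, C5, C10 as in 38)
Conditions: 2 M HCl, THF, 40 °C
Reagents that add atoms: water, O
Why: Acid hydrolysis of the dioxolane; the benzyl ether is stable to aqueous acid.

Step 12
Reactants: 20 C9 ketone
Product: 21 C8=C9 enol triflate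
Conditions: KN(SiMe3)2, THF, −78 °C; then PhNTf2, −78 → 0 °C
Reagents that add atoms: N-phenylbis(trifluoromethanesulfonimide), O=S(=O)(N(c1ccccc1)S(=O)(=O)C(F)(F)F)C(F)(F)F
Why: Enolate O-triflation; C10 is quaternary, so only C8 can be deprotonated and the triflate is formed as a single regioisomer.

Step 13
Reactants: 22 methyl hydrogen (3R)-3-methylglutarate
Product: 24 (4S)-4-methyloxan-2-one, via hydroxy acid 23 (not isolated)
Conditions: LiOMe (1 equiv), MeOH, then evaporation; LiBH4, THF, 0 °C → rt; then 3 M HCl, rt
Reagents that add atoms: none
Why: Borohydride reduces the ester but not the lithium carboxylate, and acidification lactonises hydroxy acid 23. The stereocentre is untouched; its descriptor changes only because the priorities of the two arms change.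

Step 14
Reactants: 24 (4S)-4-methyloxan-2-one
Product: 25 methyl (3R)-5-iodo-3-methylpentanoate
Conditions: Me3SiCl, NaI, MeCN, rt → 60 °C; then MeOH, rt
Reagents that add atoms: sodium iodide, [Na+].[I-]; methanol, CO
Why: Iodotrimethylsilane made in the flask opens the lactone by iodide attack at the O–CH2 carbon, and methanol converts the silyl ester into the methyl ester. C3 is not involved; it has the configuration of C13 in 38.

Step 15
Reactants: 21 enol triflate; 25 methyl (3R)-5-iodo-3-methylpentanoate
Product: 27 methyl 18-benzyloxy-17-norlabd-8-en-15-oate (antipodal series; C4, C5, C10 and C13 as in 38), via alkylzinc iodide 26 (not isolated)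
Conditions: 25, Zn dust, LiCl, THF, 40 °C; then 21, Pd(dppf)Cl2 (5 mol %), THF–NMP, 60 °C
Reagents that add atoms: none
Why: Negishi coupling of an ester-bearing alkylzinc halide with an alkenyl triflate; zinc insertion tolerates the ester and no stereocentre is formed.

Step 16
Reactants: 27 Δ8 ester
Product: 29 methyl 18-benzyloxy-8-hydroxy-17-norlabdan-15-oate (8-OH and H-9 both on the face opposite CH3-20), via alkylborane 28 (not isolated)
Conditions: BH3·THF, THF, 0 °C → rt; then 30% H2O2, aq. NaOH, 0 °C
Reagents that add atoms: hydrogen peroxide, OO
Why: Hydroboration–oxidation of a trisubstituted alkene; boron goes to the less substituted C8 and the syn addition should come from the face away from the axial CH3-20. The C8 centre is oxidised away in step 17 and C9 then lies next to a ketone, so an error here is corrected later.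

Step 17
Reactants: 29 C8 alcohol
Product: 30 methyl 18-benzyloxy-8-oxo-17-norlabdan-15-oate (C9 chain equatorial)
Conditions: Dess–Martin periodinane, CH2Cl2, rt
Reagents that add atoms: none
Why: Neutral oxidation of a secondary alcohol to the ketone; the equatorial C9 chain is the stable arrangement.

Step 18
Reactants: 30 C8 ketone
Product: 31 methyl 18-benzyloxylabd-8(17)-en-15-oate (antipodal series)
Conditions: Ph3PCH3Br, KOtBu, toluene, rt → 80 °C
Reagents that add atoms: methyltriphenylphosphonium bromide, C[P+](c1ccccc1)(c1ccccc1)c1ccccc1.[Br-]
Why: Wittig methylenation of the α-branched ketone; the ylide reacts much faster with the ketone than with the methyl ester, and any C9 epimer equilibrates to the equatorial chain under the basic conditions.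

Step 19
Reactants: 31 exocyclic alkene
Product: 33 methyl 18-benzyloxy-8-hydroxylabdan-15-oate (all six stereocentres as in 38), via organomercurial 32 (not isolated)
Conditions: Hg(OAc)2, THF–H2O, rt; then 3 M NaOH, NaBH4, 0 °C
Reagents that add atoms: water, O
Why: Oxymercuration–demercuration, a Markovnikov hydration; axial attack of water at C8 is blocked by the syn-axial CH3-20, so water should enter equatorially and leave CH3-17 axial and cis to CH3-20.

Step 20
Reactants: 33 benzyl ether
Product: 34 methyl 8,18-dihydroxylabdan-15-oate (stereocentres as in 38)
Conditions: H2 (1 atm), Pd/C, EtOH, rt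
Reagents that add atoms: none
Why: Hydrogenolysis of the benzyl ether; no alkene is present at this stage, and the ester and the tertiary alcohol are inert.

Step 21
Reactants: 34 diol ester; 35 angelic acid
Product: 37 methyl ester of 38 (18-angelate), via mixed anhydride 36 (not isolated)
Conditions: 35, 2,4,6-trichlorobenzoyl chloride, Et3N, toluene, rt; then 34, toluene, 80 °C
Reagents that add atoms: none
Why: Yamaguchi-type esterification through the mixed anhydride without a nucleophilic catalyst, the known way to make angelates without isomerisation to tiglates; only the primary hydroxyl is acylated, the tertiary one being too hindered.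

Step 22
Reactants: 37 methyl ester angelate
Product: 38 (4S,5S,8S,9S,10R,13S)-8-hydroxy-18-[(Z)-2-methylbut-2-enoyloxy]labdan-15-oic acid
Conditions: Me3SnOH, ClCH2CH2Cl, 70 °C; then 0.1 M HCl wash
Reagents that add atoms: trimethyltin hydroxide, C[Sn](C)(C)O
Why: Trimethyltin hydroxide cleaves unhindered methyl esters under nearly neutral conditions; the neopentyl, α-branched, conjugated angelate should react far more slowly, and the tertiary alcohol and the Z-alkene are not exposed to base or acid.

## Compound list

1 | 2-methylcyclohex-2-en-1-one | CC1=CCCCC1=O | starting material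
2 | isopropenylmagnesium bromide | CC(=C)[Mg]Br | starting material
3 | bromomagnesium (3R)-2-methyl-3-(prop-1-en-2-yl)cyclohex-1-en-1-olate (not isolated) | CC(=C)[C@H]1CCCC(O[Mg]Br)=C1C | intermediate
4 | triethyl{[(3R)-2-methyl-3-(prop-1-en-2-yl)cyclohex-1-en-1-yl]oxy}silane | CC(=C)[C@H]1CCCC(O[Si](CC)(CC)CC)=C1C | intermediate
5 | 9-{2-[(1R)-2-methyl-3-(triethylsilyloxy)cyclohex-2-en-1-yl]propyl}-9-borabicyclo[3.3.1]nonane (C4 epimers; not isolated) | CC(CB1C2CCCC1CCC2)[C@H]1CCCC(O[Si](CC)(CC)CC)=C1C | intermediate
6 | 2-[(1R)-2-methyl-3-(triethylsilyloxy)cyclohex-2-en-1-yl]propan-1-ol (C4 epimers) | CC(CO)[C@H]1CCCC(O[Si](CC)(CC)CC)=C1C | intermediate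
7 | triethylsilyl ether of 6 (C4 epimers) | CC(CO[Si](CC)(CC)CC)[C@H]1CCCC(O[Si](CC)(CC)CC)=C1C | intermediate
8 | acrolein | C=CC=O | starting material
9 | (2S,3R)-2-[(1R)-1-hydroxyprop-2-en-1-yl]-2-methyl-3-[1-(triethylsilyloxy)propan-2-yl]cyclohexan-1-one (C4 epimers; not isolated) | C=C[C@@H](O)[C@@]1(C)C(=O)CCC[C@@H]1C(C)CO[Si](CC)(CC)CC | intermediate
10 | (2S,3R)-2-[(1R)-1-hydroxyprop-2-en-1-yl]-3-(1-hydroxypropan-2-yl)-2-methylcyclohexan-1-one (C4 epimers) | C=C[C@@H](O)[C@@]1(C)C(=O)CCC[C@@H]1C(C)CO | intermediate
11 | lactol of 10 (C18 hemiacetal closed on the C1 oxygen; not isolated) | OC1C(C)[C@H]2CCCC(=O)[C@]2(C)[C@@H](C=C)O1 | intermediate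
12 | vinyl δ-lactone on ring B with C9 ketone (vinyl cis to CH3-20, H-5 trans to CH3-20; C4 epimers) | O=C1C(C)[C@H]2CCCC(=O)[C@]2(C)[C@@H](C=C)O1 | intermediate
13 | vinyl δ-lactone on ring B with C9 dioxolane (C4 epimers) | O=C1C(C)[C@H]2CCCC3(OCCO3)[C@]2(C)[C@@H](C=C)O1 | intermediate
14 | tert-butyldimethylsilyl ketene acetal of 13 (C4=C18; not isolated) | CC(C)(C)[Si](C)(C)OC1=C(C)[C@H]2CCCC3(OCCO3)[C@]2(C)[C@@H](C=C)O1 | intermediate
15 | tert-butyldimethylsilyl ester of 16 (not isolated) | CC(C)(C)[Si](C)(C)OC(=O)[C@@]1(C)CC=C[C@]2(C)[C@@H]1CCCC23OCCO3 | intermediate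
16 | octalin C18 acid with C1=C2 and C9 dioxolane (C4, C5, C10 as in 38) | OC(=O)[C@@]1(C)CC=C[C@]2(C)[C@@H]1CCCC23OCCO3 | intermediate
17 | decalin C18 acid with C9 dioxolane | OC(=O)[C@@]1(C)CCC[C@]2(C)[C@@H]1CCCC23OCCO3 | intermediate
18 | C18 alcohol with C9 dioxolane | OC[C@@]1(C)CCC[C@]2(C)[C@@H]1CCCC23OCCO3 | intermediate
19 | C18 benzyl ether with C9 dioxolane | C(OCc1ccccc1)[C@@]1(C)CCC[C@]2(C)[C@@H]1CCCC23OCCO3 | intermediate
20 | 18-benzyloxy C9 ketone | C(OCc1ccccc1)[C@@]1(C)CCC[C@]2(C)[C@@H]1CCCC2=O | intermediate
21 | 18-benzyloxy C8=C9 enol triflate | C(OCc1ccccc1)[C@@]1(C)CCC[C@]2(C)[C@@H]1CCC=C2OS(=O)(=O)C(F)(F)F | intermediate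
22 | methyl hydrogen (3R)-3-methylglutarate | OC(=O)C[C@@H](C)CC(=O)OC | starting material
23 | (3S)-5-hydroxy-3-methylpentanoic acid (not isolated) | OC(=O)C[C@@H](C)CCO | intermediate
24 | (4S)-4-methyloxan-2-one | O=C1C[C@@H](C)CCO1 | intermediate
25 | methyl (3R)-5-iodo-3-methylpentanoate | COC(=O)C[C@@H](C)CCI | intermediate
26 | [(3R)-5-methoxy-3-methyl-5-oxopentyl]zinc iodide (not isolated) | COC(=O)C[C@@H](C)CC[Zn]I | intermediate
27 | methyl 18-benzyloxy-17-norlabd-8-en-15-oate (antipodal series, 13S) | C(OCc1ccccc1)[C@@]1(C)CCC[C@]2(C)[C@@H]1CCC=C2CC[C@H](C)CC(=O)OC | intermediate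
28 | C8 borane from 27 (boron and H-9 on the face opposite CH3-20; not isolated) | C(OCc1ccccc1)[C@@]1(C)CCC[C@]2(C)[C@@H]1CC[C@H]([BH2])[C@H]2CC[C@H](C)CC(=O)OC | intermediate
29 | methyl 18-benzyloxy-8-hydroxy-17-norlabdan-15-oate (8-OH and H-9 trans to CH3-20) | C(OCc1ccccc1)[C@@]1(C)CCC[C@]2(C)[C@@H]1CC[C@H](O)[C@H]2CC[C@H](C)CC(=O)OC | intermediate
30 | methyl 18-benzyloxy-8-oxo-17-norlabdan-15-oate | C(OCc1ccccc1)[C@@]1(C)CCC[C@]2(C)[C@@H]1CCC(=O)[C@H]2CC[C@H](C)CC(=O)OC | intermediate
31 | methyl 18-benzyloxylabd-8(17)-en-15-oate (antipodal series) | C(OCc1ccccc1)[C@@]1(C)CCC[C@]2(C)[C@@H]1CCC(=C)[C@H]2CC[C@H](C)CC(=O)OC | intermediate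
32 | 17-(acetoxymercurio) derivative of 33 (not isolated) | C(OCc1ccccc1)[C@@]1(C)CCC[C@]2(C)[C@@H]1CC[C@](C[Hg]OC(C)=O)(O)[C@H]2CC[C@H](C)CC(=O)OC | intermediate
33 | methyl 18-benzyloxy-8-hydroxylabdan-15-oate (stereocentres as in 38) | C(OCc1ccccc1)[C@@]1(C)CCC[C@]2(C)[C@@H]1CC[C@](C)(O)[C@H]2CC[C@H](C)CC(=O)OC | intermediate
34 | methyl 8,18-dihydroxylabdan-15-oate (stereocentres as in 38) | OC[C@@]1(C)CCC[C@]2(C)[C@@H]1CC[C@](C)(O)[C@H]2CC[C@H](C)CC(=O)OC | intermediate
35 | angelic acid, (Z)-2-methylbut-2-enoic acid | C/C=C(/C)C(=O)O | starting material
36 | angelic 2,4,6-trichlorobenzoic anhydride (not isolated) | C/C=C(/C)C(=O)OC(=O)c1c(Cl)cc(Cl)cc1Cl | intermediate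
37 | methyl ester of 38 | C/C=C(/C)C(=O)OC[C@@]1(C)CCC[C@]2(C)[C@@H]1CC[C@](C)(O)[C@H]2CC[C@H](C)CC(=O)OC | intermediate
38 | (4S,5S,8S,9S,10R,13S)-8-hydroxy-18-[(Z)-2-methylbut-2-enoyloxy]labdan-15-oic acid | C/C=C(/C)C(=O)OC[C@@]1(C)CCC[C@]2(C)[C@@H]1CC[C@](C)(O)[C@H]2CC[C@H](C)CC(=O)O | target

## Step count and risks

Total: 22 steps. Longest linear sequence: 20 steps (steps 1–12 and 15–22); steps 13 and 14 prepare the side chain.

**Step 7 (key step).** The rearrangement may stall. The boat has to twist to accept the trans-fused ring B, and C3 must pass over the face of C4 that is flanked by the syn-axial CH3-20. At the temperature then needed, O-to-C silyl migration or elimination of the allylic carboxylate can overtake the [3,3] shift.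
Fallback (sets out from 13, returns at 19): the facial bias of the lactone enolate, which the sigmatropic step has to overcome, is used instead.
- Alkylation of the lithium enolate of 13 with benzyl chloromethyl ether (LiN(iPr)2, THF, −78 °C) should enter anti to CH3-20 and give the benzyloxymethyl lactone F1. In F1 the new CH2O carbon takes the role of C18 and the lactone carbonyl carbon that of C3.
- Reduction with iBu2AlH would give the lactol F2, and Wittig methylenation (Ph3P=CH2) the diene alcohol F3.
- Ring-closing metathesis with the second-generation Grubbs catalyst RuCl2(=CHPh)(H2IMes)(PCy3) would close ring A at C2=C3 and give the octalinol F4.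
- Hydrogenation over RhCl(PPh3)3 would give the decalinol F5. Barton–McCombie removal of the C1 hydroxyl through the xanthate F6 (NaH, CS2, MeI; then Bu3SnH, AIBN) would give 19.

**Step 4.** Selectivity at C1 may be low, because the open and closed transition states differ little in energy for a tetrasubstituted enol ether. Conjugate addition or polymerisation of acrolein under BF3 may also compete.
Fallback (sets out from 7, returns at 9): the aldol is stopped before the acid treatment, so that 9 is isolated together with its C1 epimer F7. Dess–Martin oxidation of the mixture erases C1 and gives the enedione F8. Reduction with BH3·SMe2 and the matching antipode of the B-methyl diphenylprolinol oxazaborolidine (Corey–Bakshi–Shibata reduction) would set C1 under catalyst control and return 9.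

**Step 16.** Borane may reduce the C15 methyl ester while the hindered C8=C9 alkene reacts slowly.
Fallback (sets out from 27, returns at 29): epoxidation with mCPBA from the face opposite CH3-20 would give the 8,9-epoxide F9. Ti(C5H5)2Cl (made from Ti(C5H5)2Cl2 and Zn), a trivalent titanium reagent that leaves esters alone, would open it to the tertiary C9 radical, and hydrogen transfer from 1,4-cyclohexadiene would give 29. A C9 epimer, if formed, is corrected at ketone 30.

**Step 19.** Facial selectivity of water attack at C8 may be insufficient, giving some of the C8 epimer.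
Fallback (sets out from 31, returns at 33): epoxidation with mCPBA from the equatorial face would give the 8,17-epoxide F10. Opening with MgI2 at the primary C17 would give the iodohydrin F11, and Bu3SnH with AIBN would remove the iodine to give 33.

**Step 22.** The angelate may be lost or isomerised while the methyl ester is cleaved.
Fallback (sets out from 34, returns at 38): saponification with LiOH before the angelate is present would give the dihydroxy acid F12. Allyl bromide and Cs2CO3 in DMF would give the allyl ester F13, and the conditions of step 21 the allyl ester angelate F14. Pd(PPh3)4 (zerovalent palladium) and morpholine would then remove the allyl group under neutral conditions to give 38.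

## Further compounds

F1 | step 7 | C4-(benzyloxymethyl) derivative of lactone 13 (CH2OBn trans to CH3-20 on the lactone ring) | O=C1[C@](C)(COCc4ccccc4)[C@H]2CCCC3(OCCO3)[C@]2(C)[C@@H](C=C)O1
F2 | step 7 | lactol from F1 | OC1[C@](C)(COCc4ccccc4)[C@H]2CCCC3(OCCO3)[C@]2(C)[C@@H](C=C)O1
F3 | step 7 | diene alcohol (vinyl on C4, hydroxyallyl on C10) | C=C[C@](C)(COCc4ccccc4)[C@H]2CCCC3(OCCO3)[C@]2(C)[C@@H](C=C)O
F4 | step 7 | 18-benzyloxy octalin-1-ol with C2=C3 and C9 dioxolane | C(OCc1ccccc1)[C@@]1(C)C=C[C@@H](O)[C@]2(C)[C@@H]1CCCC23OCCO3
F5 | step 7 | 18-benzyloxy decalin-1-ol with C9 dioxolane | C(OCc1ccccc1)[C@@]1(C)CC[C@@H](O)[C@]2(C)[C@@H]1CCCC23OCCO3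
F6 | step 7 | S-methyl xanthate of F5 | C(OCc1ccccc1)[C@@]1(C)CC[C@@H](OC(=S)SC)[C@]2(C)[C@@H]1CCCC23OCCO3
F7 | step 4 | C1 epimer of 9 | C=C[C@H](O)[C@@]1(C)C(=O)CCC[C@@H]1C(C)CO[Si](CC)(CC)CC
F8 | step 4 | enedione (2-acryloyl-2-methylcyclohexanone with the silyloxypropyl group on C5) | C=CC(=O)[C@@]1(C)C(=O)CCC[C@@H]1C(C)CO[Si](CC)(CC)CC
F9 | step 16 | 8,9-epoxide of 27 (oxygen trans to CH3-20) | C(OCc1ccccc1)[C@@]1(C)CCC[C@]2(C)[C@@H]1CC[C@@H]3O[C@]23CC[C@H](C)CC(=O)OC
F10 | step 19 | 8,17-epoxide of 31 (oxygen equatorial) | C(OCc1ccccc1)[C@@]1(C)CCC[C@]2(C)[C@@H]1CC[C@@]3(CO3)[C@H]2CC[C@H](C)CC(=O)OC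
F11 | step 19 | 17-iodo derivative of 33 | C(OCc1ccccc1)[C@@]1(C)CCC[C@]2(C)[C@@H]1CC[C@](CI)(O)[C@H]2CC[C@H](C)CC(=O)OC
F12 | step 22 | 8,18-dihydroxylabdan-15-oic acid (stereocentres as in 38) | OC[C@@]1(C)CCC[C@]2(C)[C@@H]1CC[C@](C)(O)[C@H]2CC[C@H](C)CC(=O)O
F13 | step 22 | allyl ester of F12 | OC[C@@]1(C)CCC[C@]2(C)[C@@H]1CC[C@](C)(O)[C@H]2CC[C@H](C)CC(=O)OCC=C
F14 | step 22 | allyl ester of 38 | C/C=C(/C)C(=O)OC[C@@]1(C)CCC[C@]2(C)[C@@H]1CC[C@](C)(O)[C@H]2CC[C@H](C)CC(=O)OCC=C
A1 | alternative 1 | 18-(tert-butyldimethylsilyloxy)-ent-sclareolide | CC(C)(C)[Si](C)(C)OC[C@@]1(C)CCC[C@]2(C)[C@@H]1CC[C@](C)(OC(=O)C3)[C@H]23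
A2 | alternative 2 | methyl ent-labd-1-en-18-oate 8-(tert-butyldimethylsilyl) 15-(tert-butyldiphenylsilyl) diether | COC(=O)[C@@]1(C)CC=C[C@]2(C)[C@@H]1CC[C@H](O[Si](C)(C)C(C)(C)C)[C@H]2CC[C@H](C)CCO[Si](c3ccccc3)(c3ccccc3)C(C)(C)C
A3 | alternative 3 | 18-benzyloxy-15-(tert-butyldiphenylsilyloxy)-ent-labd-8(17)-en-6-one | C(OCc1ccccc1)[C@@]2(C)CCC[C@]3(C)[C@@H]2C(=O)CC(=C)[C@H]3CC[C@H](C)CCO[Si](c4ccccc4)(c4ccccc4)C(C)(C)C
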